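The numbers in the tables stem from a simulated flask for an exercise; noise was put on by code.

Which is there more of in this flask, G or L, and how does their ratio stand at the two asked times?

- ratio of G to L at 0.50 s
- ratio of G to L at 6.0 min
- which of G and L there is more of at 6.0 min

| flask | Q | E | J | remark | time |
|---|---|---|---|---|---|
| north-west | 0.020 M | 0.030 M | 2.5 mM | run made earlier |  |
| north-east | 0.020 M | 0.030 M | 3.8 mM | run made earlier |  |
| south | 0.010 M | 0.030 M | 5 mM | run made earlier |  |
| flask | 0.020 M | 0.0300 M | 5.00 mM |  | 6.0 min |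

- north-west (time / min: G / %, L / %, Q / %): 0.250: 18.5, 14.1, 55.5; 0.500: 28.9, 21.5, 37.8; 0.833: 35.9, 25.0, 22.5; 1.33: 41.9, 29.1, 12.4; 2.00: 43.4, 32.0, 6.6; 4.00: 47.2, 33.5, 0
- north-east (time / min: G / %, L / %, Q / %): 0.667: 32.0, 23.1, 28.2; 1.33: 40.5, 26.7, 13.2; 2.00: 44.1, 30.7, 6.8; 2.50: 45.5, 31.0, 6.0; 3.00: 45.1, 32.0, 3.3; 4.00: 45.8, 30.5, 1.2
- south (time / min: G / %, L / %, Q / %): 0.250: 22.0, 16.0, 54.7; 0.500: 31.1, 22.3, 35.5; 1.00: 41.4, 32.7, 16.8; 2.00: 49.4, 33.8, 4.7; 4.00: 50.4, 36.6, 0.2

(standard deviation of a reading: 1 percentage point)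



I turn the question round and ask what the readings would have to show for L to lead. I follow one molecule that ends in G or L. From the last readings of the three runs taken together, G over G plus L is 0.588, and I call this chance of ending in G the fork chance. For L to lead, it has to fall below 0.5. Run by run it reads 0.585, 0.600 and 0.579, while c(J)/c(Q) runs from 0.125 to 0.500, and this flask, at 0.250, lies inside that range. The late lead of G averages 14 percentage points, against a scatter of 1 point per reading. So I commit to G ahead, with a ratio, the selectivity factor, of 1.43 at 6.0 min. I carry that ratio to 0.50 s less firmly: the earliest reading stands at 0.250 min.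

The forecast gives 1.36 (1.1 to 1.55) at 0.50 s and 1.42 (1.32 to 1.53) at 6.0 min, with G ahead, since “G and L look like parallel products with a fixed split”.

The flask gives 1.40 at 0.50 s and 1.46 at 6.0 min, with G ahead, 46.4 % against 31.7 %.

    Q ⇌ J (K = 0.112, k = 1.85 s⁻¹)
    Q + E → L (k = 0.552 M⁻¹ s⁻¹)
    E + J → G (k = 6.23 M⁻¹ s⁻¹)
    Q + L → Z (k = 0.271 M⁻¹ s⁻¹)
    2 J → D (k = 12.8 M⁻¹ s⁻¹)
    Q → X (k = 1.14 × 10⁻⁵ s⁻¹)

This flask's fork chance is 0.594 at 6.0 min and 0.583 at 0.50 s. Part of the reason it stands there at 0.50 s is the way back from J to Q: the same flask run without that way back gives a ratio of 9.42 at 0.50 s, a fork chance of 0.904. The neighbour charged with 0.0080 M of Q has a fork chance of 0.572 at 6.00 min, a ratio of 1.34.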